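The piperidine is cut at N1'–C2'. C2' is the benzylic carbon on C8 of ring A and sits ortho to the C8a oxygen, so it can be the exocyclic carbon of an ortho-quinone methide. In one operation a chiral phosphoric acid dehydrates a racemic ortho-hydroxybenzylic alcohol to this planar intermediate and delivers the tethered carbamate nitrogen to one face, closing the piperidine and setting the only stereocenter (R). The precursor is open-chain: a 2-hydroxy-4,6-dimethoxyphenyl ring carrying a 1-hydroxypentyl chain that ends in NHCO2Me. The carbamate later becomes N-methyl and the free phenol becomes O1 of ring C.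

Key step: step 5

Remark on labels: flavone numbering is used (O1 to C8a; ring A is the benzo ring, ring C the pyranone); piperidine atoms are primed.
Assumption: the sense of induction cannot be predicted with confidence for this substrate; the catalyst is to be used as the enantiomer that screening shows to deliver the R product.

Step 1
Reactants: 1 2-piperidone; 2 methyl chloroformate
Product: 3 methyl 2-oxopiperidine-1-carboxylate
Conditions: n-BuLi (1.05 equiv), THF, −78 °C; then 2, −78 °C → rt
Reagents that add atoms: methyl chloroformate (2), COC(=O)Cl
Why: N-acylation of the lithium lactamate by the chloroformate (imide formation) is fast at low temperature and should give the activated N-acyl lactam; no stereocenter is formed.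

Step 2
Reactants: 4 1,3,5-trimethoxybenzene; 3 methyl 2-oxopiperidine-1-carboxylate
Product: 6 methyl N-[5-oxo-5-(2,4,6-trimethoxyphenyl)pentyl]carbamate, via 2,4,6-trimethoxyphenyllithium 5 (not isolated)
Conditions: n-BuLi, TMEDA, THF, 0 °C → rt; then 3, −78 °C → −20 °C; then H2O
Reagents that add atoms: none
Why: Directed ortho-lithiation of the symmetric arene gives a single aryllithium, whose addition to the ring carbonyl of the N-alkoxycarbonyl lactam (nucleophilic acyl substitution with ring opening) releases a carbamate anion and a hindered ketone, so a second addition should not follow.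

Step 3
Reactants: 6 methyl N-[5-oxo-5-(2,4,6-trimethoxyphenyl)pentyl]carbamate
Product: 7 methyl N-[5-(2-hydroxy-4,6-dimethoxyphenyl)-5-oxopentyl]carbamate
Conditions: BCl3 (2.5 equiv), CH2Cl2, −78 °C → 0 °C; then H2O
Reagents that add atoms: none
Why: Chelation-assisted ether cleavage: BCl3 bridges the ketone oxygen and one of the two equivalent ortho methoxy groups, chloride removes that methyl, and the boron chelate so formed shields the second ortho ether, while the para ether and the methyl carbamate should survive at low temperature.

Step 4
Reactants: 7 methyl N-[5-(2-hydroxy-4,6-dimethoxyphenyl)-5-oxopentyl]carbamate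
Product: 8 racemic methyl N-[5-hydroxy-5-(2-hydroxy-4,6-dimethoxyphenyl)pentyl]carbamate
Conditions: NaBH4 (3 equiv), THF/MeOH, 0 °C; pH 7 phosphate buffer work-up, cold; used crude
Reagents that add atoms: none
Why: Borohydride reduction of the aryl ketone leaves the carbamate untouched; the carbinol center is made racemic on purpose because the next step erases it, and cold neutral work-up without chromatography should keep the acid-labile alcohol from ionising.

Step 5
Reactants: 8 racemic methyl N-[5-hydroxy-5-(2-hydroxy-4,6-dimethoxyphenyl)pentyl]carbamate
Product: 10 methyl (R)-2-(2-hydroxy-4,6-dimethoxyphenyl)piperidine-1-carboxylate, via ortho-quinone methide 9 (not isolated)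
Conditions: 3,3'-bis(2,4,6-triisopropylphenyl)-1,1'-binaphthyl-2,2'-diyl hydrogen phosphate (10 mol %, its enantiomer chosen for the R piperidine), 4 Å molecular sieves, toluene (0.02 M), −40 °C; Et3N quench
Reagents that add atoms: none
Why: Proposed new method: the phosphoric acid protonates the benzylic hydroxyl of 8 and water leaves with electron push from the ortho phenol and the two methoxy groups, so both enantiomers of 8 drain into the same planar ortho-quinone methide 9, which stays hydrogen-bonded to the phosphate. The closest known reaction type is the chiral phosphoric acid-catalysed conjugate addition of external nucleophiles to ortho-quinone methides generated in situ from ortho-hydroxybenzyl alcohols; a tethered carbamate nitrogen closing onto a 2,4,6-trioxygenated quinone methide has not been shown. The piperidine closes in a 6-exo-trig aza-Michael attack of the carbamate nitrogen on the exocyclic methide carbon (N1'–C2'), which restores the aromatic ring and returns the free phenol. The new stereocenter C2' is set by the catalyst: its P–OH holds the quinone methide oxygen and its P=O accepts the carbamate N–H, so the tether should reach only the face left open by the 2,4,6-triisopropylphenyl walls of the binaphthyl pocket. The step needs enantioface selectivity over closure of a free benzylic cation; the substrate helps because the methoxy group ortho to the methide carbon should allow only the Z alkylidene geometry and the phenol oxygen and N–H give the catalyst two anchoring points, while toluene, low temperature, sieves and high dilution keep the ion pair tight and suppress dimerisation.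

Step 6
Reactants: 10 methyl (R)-2-(2-hydroxy-4,6-dimethoxyphenyl)piperidine-1-carboxylate
Product: 11 (R)-3,5-dimethoxy-2-(1-methylpiperidin-2-yl)phenol
Conditions: LiAlH4 (4 equiv), THF, 0 °C → 65 °C; then H2O, aq. NaOH
Reagents that add atoms: none
Why: Hydride reduction of a carbamate to an N-methyl amine (LiAlH4, through the formamide and iminium stages) runs under basic conditions in which C2' is neither acidic nor prone to ionise, so the R center should be carried through.

Step 7
Reactants: 11 (R)-3,5-dimethoxy-2-(1-methylpiperidin-2-yl)phenol
Product: 13 1-[2-hydroxy-4,6-dimethoxy-3-[(2R)-1-methylpiperidin-2-yl]phenyl]ethan-1-one, via aryl acetate 12 (not isolated)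
Conditions: Ac2O (1.2 equiv), BF3·OEt2 (5 equiv), CH2Cl2, 0 °C → 40 °C; then H2O
Reagents that add atoms: acetic anhydride, CC(=O)OC(C)=O
Why: Friedel–Crafts acetylation by way of O-acetylation and BF3-promoted Fries rearrangement should place the acetyl group on the only free carbon ortho to the phenol, the future C4a, because boron chelation between the phenol oxygen and the new carbonyl favours that position, while the amine is tied up by the Lewis acid and C2' should not ionise at this temperature.

Step 8
Reactants: 13 1-[2-hydroxy-4,6-dimethoxy-3-[(2R)-1-methylpiperidin-2-yl]phenyl]ethan-1-one; 14 benzoyl chloride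
Product: 15 1-[2-hydroxy-4,6-dimethoxy-3-[(2R)-1-methylpiperidin-2-yl]phenyl]-3-phenylpropane-1,3-dione
Conditions: LiN(SiMe3)2 (4 equiv), THF, −78 °C → −10 °C; then 14 (1.05 equiv), −78 °C → rt; then H2O
Reagents that add atoms: benzoyl chloride (14), O=C(Cl)c1ccccc1
Why: Claisen-type C-benzoylation of the lithium phenoxide–enolate dianion should give the 1,3-diketone directly, the one-flask equivalent of O-benzoylation and Baker–Venkataraman rearrangement, since any aryl benzoate formed is rearranged by the excess amide base, and the tertiary amine and C2' are inert to these conditions.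

Step 9
Reactants: 15 1-[2-hydroxy-4,6-dimethoxy-3-[(2R)-1-methylpiperidin-2-yl]phenyl]-3-phenylpropane-1,3-dione
Product: 16 5,7-dimethoxy-8-[(2R)-1-methylpiperidin-2-yl]-2-phenyl-4H-chromen-4-one
Conditions: conc. HCl, AcOH, 50 °C
Reagents that add atoms: none
Why: Acid-catalysed cyclodehydration (closing stage of the Baker–Venkataraman flavone synthesis): the only free phenol, at the future C8a, adds to the benzoyl carbonyl and water is lost, so ring C can form only with the piperidine at C8, while the protonated amine and the acyl-deactivated ring A should keep C2' from ionising.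

Step 10
Reactants: 16 5,7-dimethoxy-8-[(2R)-1-methylpiperidin-2-yl]-2-phenyl-4H-chromen-4-one
Product: 17 5,7-dihydroxy-8-[(2R)-1-methylpiperidin-2-yl]-2-phenyl-4H-chromen-4-one
Conditions: BBr3 (6 equiv), CH2Cl2, −78 °C → rt; then H2O
Reagents that add atoms: none
Why: Lewis acid cleavage of aryl methyl ethers by BBr3 should remove the C5 ether quickly through chelation to the C4 carbonyl and the C7 ether more slowly, with excess reagent covering the amine and carbonyl, and staying at or below room temperature avoids the Wessely–Moser isomerisation of ring C and the C2'–N ionisation that hot protic acids could cause.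

Compound list
1 | 2-piperidone | O=C1CCCCN1 | starting material
2 | methyl chloroformate | COC(=O)Cl | starting material
3 | methyl 2-oxopiperidine-1-carboxylate | COC(=O)N1CCCCC1=O | intermediate
4 | 1,3,5-trimethoxybenzene | COc1cc(OC)cc(OC)c1 | starting material
5 | 2,4,6-trimethoxyphenyllithium (formed in the flask, not isolated) | [Li]c1c(OC)cc(OC)cc1OC | intermediate
6 | methyl N-[5-oxo-5-(2,4,6-trimethoxyphenyl)pentyl]carbamate | COC(=O)NCCCCC(=O)c1c(OC)cc(OC)cc1OC | intermediate
7 | methyl N-[5-(2-hydroxy-4,6-dimethoxyphenyl)-5-oxopentyl]carbamate | COC(=O)NCCCCC(=O)c1c(O)cc(OC)cc1OC | intermediate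
8 | racemic methyl N-[5-hydroxy-5-(2-hydroxy-4,6-dimethoxyphenyl)pentyl]carbamate | COC(=O)NCCCCC(O)c1c(O)cc(OC)cc1OC | intermediate
9 | methyl N-[(5Z)-5-(2,4-dimethoxy-6-oxocyclohexa-2,4-dien-1-ylidene)pentyl]carbamate (ortho-quinone methide, geometry as expected, not isolated) | COC(=O)NCCCC/C=C1\C(=O)C=C(OC)C=C1OC | intermediate
10 | methyl (R)-2-(2-hydroxy-4,6-dimethoxyphenyl)piperidine-1-carboxylate | COC(=O)N1CCCC[C@@H]1c1c(O)cc(OC)cc1OC | intermediate
11 | (R)-3,5-dimethoxy-2-(1-methylpiperidin-2-yl)phenol | CN1CCCC[C@@H]1c1c(O)cc(OC)cc1OC | intermediate
12 | (R)-3,5-dimethoxy-2-(1-methylpiperidin-2-yl)phenyl acetate (not isolated) | CN1CCCC[C@@H]1c1c(OC(C)=O)cc(OC)cc1OC | intermediate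
13 | 1-[2-hydroxy-4,6-dimethoxy-3-[(2R)-1-methylpiperidin-2-yl]phenyl]ethan-1-one | CN1CCCC[C@@H]1c1c(O)c(C(C)=O)c(OC)cc1OC | intermediate
14 | benzoyl chloride | O=C(Cl)c1ccccc1 | starting material
15 | 1-[2-hydroxy-4,6-dimethoxy-3-[(2R)-1-methylpiperidin-2-yl]phenyl]-3-phenylpropane-1,3-dione | CN1CCCC[C@@H]1c1c(O)c(C(=O)CC(=O)c2ccccc2)c(OC)cc1OC | intermediate
16 | 5,7-dimethoxy-8-[(2R)-1-methylpiperidin-2-yl]-2-phenyl-4H-chromen-4-one | CN1CCCC[C@@H]1c1c(OC)cc(OC)c2c(=O)cc(-c3ccccc3)oc12 | intermediate
17 | 5,7-dihydroxy-8-[(2R)-1-methylpiperidin-2-yl]-2-phenyl-4H-chromen-4-one | CN1CCCC[C@@H]1c1c(O)cc(O)c2c(=O)cc(-c3ccccc3)oc12 | target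

Total step count: 10. Longest linear sequence: 10 steps (2-piperidone to the target; the arene enters at step 2).

Steps most likely to fail

Step 5. The ring may close through a free benzylic cation outside the catalyst pocket, the product may lose enantiomeric purity by acid-promoted reionisation of the C2'–N bond, or the quinone methide may dimerise. The fallback replaces asymmetric catalysis by racemic closure and classical resolution, all known chemistry. It sets out from 8: catalytic p-toluenesulfonic acid monohydrate in CH2Cl2 at 0 °C should close the ring to racemic methyl 2-(2-hydroxy-4,6-dimethoxyphenyl)piperidine-1-carboxylate F1. LiAlH4 in THF should reduce this to racemic 3,5-dimethoxy-2-(1-methylpiperidin-2-yl)phenol F2. Fractional crystallisation with O,O'-di-p-toluoyltartaric acid is then expected to give the 1:1 salt of the R amine with O,O'-di-p-toluoyltartaric acid F3; the acid is used as whichever enantiomer makes the salt of the R amine the less soluble one, judged by HPLC on a chiral phase. Aqueous NaHCO3 liberates the free base, which is 11, and the route continues at step 7.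

Step 4. The hydrogen-bonded, electron-rich ketone may reduce slowly, the phenoxide may expel the borate and let hydride add to the resulting quinone methide (over-reduction to the alkyl chain), or the alcohol may ionise and close unselectively during isolation. The fallback masks the phenol during the reduction and sets out from 7. TBSCl and imidazole in DMF should give methyl N-[5-[2-(tert-butyldimethylsilyloxy)-4,6-dimethoxyphenyl]-5-oxopentyl]carbamate F4. NaBH4 in THF/EtOH at 0 °C should reduce this ordinary aryl ketone to racemic methyl N-[5-[2-(tert-butyldimethylsilyloxy)-4,6-dimethoxyphenyl]-5-hydroxypentyl]carbamate F5, in which no phenoxide can trigger elimination. Tetrabutylammonium fluoride (Bu4NF) buffered with AcOH in THF at 0 °C then frees the phenol to give 8, which goes directly into step 5.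

Step 7. Acetylation may occur at the ring carbon between the two methoxy groups (the future C6) instead of the carbon ortho to the phenol, or the Lewis acid may promote C2'–N ionisation and erode configurational purity. The fallback uses a base-mediated, phenoxide-directed carbon–carbon bond formation and sets out from 11. MgCl2, Et3N and paraformaldehyde in MeCN at reflux (magnesium phenoxide-directed ortho-formylation) should give 2-hydroxy-4,6-dimethoxy-3-[(2R)-1-methylpiperidin-2-yl]benzaldehyde F6. Excess MeMgBr in THF at 0 °C should add to give 1-[2-hydroxy-4,6-dimethoxy-3-[(2R)-1-methylpiperidin-2-yl]phenyl]ethan-1-ol F7, as a mixture at the new carbinol carbon, which is of no consequence. MnO2 in CH2Cl2 should oxidise the benzylic alcohol to 13, and the route continues at step 8.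

Further compounds
F1 | step 5 | racemic methyl 2-(2-hydroxy-4,6-dimethoxyphenyl)piperidine-1-carboxylate | COC(=O)N1CCCCC1c1c(O)cc(OC)cc1OC
F2 | step 5 | racemic 3,5-dimethoxy-2-(1-methylpiperidin-2-yl)phenol | CN1CCCCC1c1c(O)cc(OC)cc1OC
F3 | step 5 | 1:1 salt of (R)-3,5-dimethoxy-2-(1-methylpiperidin-2-yl)phenol with O,O'-di-p-toluoyltartaric acid (one enantiomer; acid stereochemistry not shown) | CN1CCCC[C@@H]1c1c(O)cc(OC)cc1OC.OC(=O)C(OC(=O)c1ccc(C)cc1)C(OC(=O)c1ccc(C)cc1)C(O)=O
F4 | step 4 | methyl N-[5-[2-(tert-butyldimethylsilyloxy)-4,6-dimethoxyphenyl]-5-oxopentyl]carbamate | COC(=O)NCCCCC(=O)c1c(O[Si](C)(C)C(C)(C)C)cc(OC)cc1OC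
F5 | step 4 | racemic methyl N-[5-[2-(tert-butyldimethylsilyloxy)-4,6-dimethoxyphenyl]-5-hydroxypentyl]carbamate | COC(=O)NCCCCC(O)c1c(O[Si](C)(C)C(C)(C)C)cc(OC)cc1OC
F6 | step 7 | 2-hydroxy-4,6-dimethoxy-3-[(2R)-1-methylpiperidin-2-yl]benzaldehyde | CN1CCCC[C@@H]1c1c(O)c(C=O)c(OC)cc1OC
F7 | step 7 | 1-[2-hydroxy-4,6-dimethoxy-3-[(2R)-1-methylpiperidin-2-yl]phenyl]ethan-1-ol | CN1CCCC[C@@H]1c1c(O)c(C(C)O)c(OC)cc1OC
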